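I have 5 questions about 4 flasks, and I follow one thing through them: how the starting material divides between going to homo dimer and going to product.

| flask | starting material | coupling partner | temperature | time | remark |
|---|---|---|---|---|---|
| ochre | 0.10 M | 0.180 M (fed, over 12 min) | 5 °C | 30 min | all else is in the flask from the start; the feed brings no volume worth counting |
| blue | 0.10 M (fed, over 12 min) | 0.180 M |  | 30 min | the addition at −35 °C, then warmed to 5 °C; the feed brings no volume worth counting |
| violet | 0.10 M (fed, over 12 min) | 0.180 M | 5 °C | 30 min | all else is in the flask from the start; the feed brings no volume worth counting |
| green | 0.10 M | 0.180 M | 5 °C | 30 min | everything together at the start |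

1. the flask that comes out highest in amount of homo dimer, in percent of the starting material charged, or "all alike" when all lie within 1.5 percentage points (ochre / blue / violet / green / all alike)
2. homo dimer at the end, in percent of the starting material charged, ochre
3. homo dimer at the end, in percent of the starting material charged, blue
4. homo dimer at the end, in percent of the starting material charged, violet
5. homo dimer at the end, in percent of the starting material charged, green

- percent here means starting material units held: one idle adduct or homo dimer counts as two
- what is said of product includes idle adduct
- for a step with 2 of a species take k times the square, and two of it per event
- at 5 °C the constants are as listed, elsewhere as the activation energies and enthalpies make them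
- in an amount of product, one idle adduct counts as one product

    coupling partner → decomposed reagent (k1 = 0.0735 min⁻¹, Ea1 = 72.0 kJ mol⁻¹)
    2 starting material → homo dimer (k2 = 1.37 M⁻¹ min⁻¹, Ea2 = 56.0 kJ mol⁻¹)
    starting material + product ⇌ idle adduct, settled at all times (K3 = 2.7 M⁻¹, ΔH3 = −34.0 kJ mol⁻¹)
    starting material + coupling partner + by-product → product + 2 by-product (k4 = 46.4 M⁻² min⁻¹, Ea4 = 38.0 kJ mol⁻¹)
    starting material + coupling partner → product + by-product (k5 = 0.0227 M⁻¹ min⁻¹, Ea5 = 69.0 kJ mol⁻¹)
    (constants at 5 °C)

Write [S] for starting material, [C] for coupling partner and [Y] for by-product. Let k_d be the homo dimer constant, k_p that of the plain coupling and k_a that of the coupling assisted by by-product. Each dimer event takes two starting material, so the dimer route consumes 2k_d[S]² while coupling consumes [S][C](k_p + k_a[Y]). I divide one by the other and call the result the split ratio ρ, a selectivity factor: ρ = 2k_d[S]/([C](k_p + k_a[Y])). The even case, ρ = 1, is the zero of my scale: there the starting material is shared equally between the routes.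

At the start of green there is no by-product, so ρ is 67.1, the split ratio at the charged amounts, which is far above even. By-product then pulls it down: the assisted step matches the plain one at [Y] = 4.89 × 10⁻⁴ M. With [S] and [C] kept at their charged ratio, ρ reaches even at [Y] = 0.0323 M. Each product brings one by-product, so that level means product at 32.3% of the charge.

Against this, coupling partner decays with a half-life of 9.43 min, shorter than the run, and that pushes ρ back up. Once a quarter of the coupling partner is in ochre, counting [S] as charged, no by-product and none of the partner as lost, ρ is 268, higher than at the start of green. So I commit to ochre as highest. My reckoning stops there, since the two drifts have to be integrated to give percentages.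

The forecast also names ochre and gives 83% for ochre, 69% for blue, 79% for violet and 71% for green, on the grounds that “Feeding the partner starves coupling most and gives the most dimer”.

The simulation puts ochre highest, with 86.7% there, 74.9% in blue, 78.6% in violet and 77.7% in green. The forecast's blue and green lie 5.9 percentage points and 6.7 points low; its blue figure is what one gets with coupling partner held at its starting value, whereas blue ends with 23.1% of its charge. At 13.6 min in ochre, the dimer step uses starting material 6.8 times as fast as the assisted step. Carried to the end amounts, the charge ratio 67.1 becomes 4.35 in ochre. Green's end amounts give a lower split ratio than ochre's, namely 1.84.

The numbers of this flask belong to no real substance; what happens was integrated by code.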